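The pyranone ring C is opened at the bond between the C3 methylene and the C4 carbonyl. C2 (benzylic, bound to O1) and C3 are read as the two carbons of a 1,1-disubstituted aryl enol ether carried on O1, and C4 as the formyl carbon of a ring A salicylaldehyde. An enantioselective rhodium-catalysed intramolecular hydroacylation adds the aldehyde C–H across C2=C3: one operation closes ring C, creates the ketone and sets the 2S centre by catalyst control. Its precursor is achiral and open, a 2-(1-arylvinyloxy)benzaldehyde carrying both prenyl groups and two MOM ethers, assembled by Mitsunobu etherification and dehydrochlorination; acid then frees the phenols.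

Key step: step 7

Remark: the sense of induction of the bisphosphine in step 7 cannot be assigned in advance; the enantiomer of DTBM-SEGPHOS that furnishes 12 is the one taken.

Step 1
Reactants: 1 2,4,6-trihydroxybenzaldehyde; 2 1-bromo-3-methylbut-2-ene (prenyl bromide)
Product: 3 2,4,6-trihydroxy-3-(3-methylbut-2-en-1-yl)benzaldehyde
Conditions: 2 (0.9 equiv), DBU (1.0 equiv), THF, 0 °C to rt
Reagents that add atoms: none
Why: Base-mediated C-alkylation (C-prenylation) of the ambident phloroglucinol-type phenoxide; the two free ring carbons of 1 are equivalent, so a single mono-C-prenyl isomer should form, and the bromide as limiting reagent restrains bis-prenylation and O-alkylation.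

Step 2
Reactants: 3 2,4,6-trihydroxy-3-(3-methylbut-2-en-1-yl)benzaldehyde
Product: 4 2-hydroxy-4,6-bis(methoxymethoxy)-3-(3-methylbut-2-en-1-yl)benzaldehyde
Conditions: MOMCl (2.1 equiv), i-Pr2NEt, CH2Cl2, 0 °C
Reagents that add atoms: chloromethyl methyl ether, COCCl
Why: Williamson-type acetalisation (MOM protection); the non-chelated 4-OH should react first and then the less hindered of the two chelated hydroxyls (6-OH, next to H), leaving free the 2-OH that lies between CHO and the prenyl group.

Step 3
Reactants: 5 3-bromo-4-methoxybenzaldehyde; 6 tributyl(3-methylbut-2-en-1-yl)stannane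
Product: 7 4-methoxy-3-(3-methylbut-2-en-1-yl)benzaldehyde
Conditions: Pd(PPh3)4 (5 mol%), DMF, 90 °C
Reagents that add atoms: none
Why: Stille cross-coupling at zerovalent palladium; reductive elimination at the less hindered allyl terminus should give the linear prenyl arene, and the aldehyde is inert to the stannane.

Step 4
Reactants: 7 4-methoxy-3-(3-methylbut-2-en-1-yl)benzaldehyde
Product: 9 rac-2-chloro-1-[4-methoxy-3-(3-methylbut-2-en-1-yl)phenyl]ethan-1-ol, via lithium alkoxide 8 (not isolated)
Conditions: ICH2Cl, MeLi·LiBr, THF, −78 °C; then AcOH, −78 °C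
Reagents that add atoms: chloroiodomethane, ClCI
Why: Lithium carbenoid 1,2-addition to the aldehyde, with chloromethyllithium generated by iodine–lithium exchange in the presence of 7; the cold acetic acid quench should trap alkoxide 8 before it closes to the epoxide, and the new centre is made racemic on purpose because step 6 erases it.

Step 5
Reactants: 4 2-hydroxy-4,6-bis(methoxymethoxy)-3-(3-methylbut-2-en-1-yl)benzaldehyde; 9 rac-2-chloro-1-[4-methoxy-3-(3-methylbut-2-en-1-yl)phenyl]ethan-1-ol
Product: 10 rac-2-{2-chloro-1-[4-methoxy-3-(3-methylbut-2-en-1-yl)phenyl]ethoxy}-4,6-bis(methoxymethoxy)-3-(3-methylbut-2-en-1-yl)benzaldehyde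
Conditions: PPh3, DIAD, THF, 0 °C to rt
Reagents that add atoms: none
Why: Mitsunobu etherification; the chelated phenol 4 is acidic enough to protonate the betaine, and the p-alkoxybenzylic oxyphosphonium ion is reactive enough to be captured by the hindered phenoxide, the configuration at the benzylic carbon being irrelevant.

Step 6
Reactants: 10 rac-2-{2-chloro-1-[4-methoxy-3-(3-methylbut-2-en-1-yl)phenyl]ethoxy}-4,6-bis(methoxymethoxy)-3-(3-methylbut-2-en-1-yl)benzaldehyde
Product: 11 2-({1-[4-methoxy-3-(3-methylbut-2-en-1-yl)phenyl]ethenyl}oxy)-4,6-bis(methoxymethoxy)-3-(3-methylbut-2-en-1-yl)benzaldehyde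
Conditions: t-BuOK (1.5 equiv), THF, 0 °C to rt; chromatography on Et3N-deactivated silica
Reagents that add atoms: none
Why: E2 dehydrochlorination of a β-chloroalkyl aryl ether to the aryl vinyl ether; the only hydrogen β to chlorine is the benzylic α-oxy hydrogen, the aldehyde is not enolisable, and the conjugated 1,1-disubstituted enol ether should result.

Step 7
Reactants: 11 2-({1-[4-methoxy-3-(3-methylbut-2-en-1-yl)phenyl]ethenyl}oxy)-4,6-bis(methoxymethoxy)-3-(3-methylbut-2-en-1-yl)benzaldehyde
Product: 12 (2S)-5,7-bis(methoxymethoxy)-2-[4-methoxy-3-(3-methylbut-2-en-1-yl)phenyl]-8-(3-methylbut-2-en-1-yl)chroman-4-one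
Conditions: [Rh(cod)Cl]2 (2.5 mol%), DTBM-SEGPHOS (5 mol%, enantiomer chosen for the 2S product), NaB[3,5-(CF3)2C6H3]4 (5 mol%), 1,4-dioxane, 60–80 °C
Reagents that add atoms: none
Why: Proposed new method: oxidative addition of the aldehyde C–H bond of 11 to the cationic monovalent rhodium bisphosphine complex gives an acyl rhodium hydride, the tethered enol ether inserts into Rh–H with hydride going to the internal carbon (future C2) and rhodium to the terminal CH2 (future C3), and C–C reductive elimination from the seven-membered acyl alkyl rhodacycle forms the C3–C4 bond. The closest known reaction type is the rhodium/DTBM-SEGPHOS-catalysed enantioselective endo hydroacylation of ortho-allylbenzaldehydes carrying 1,1-disubstituted alkenes to 3-substituted tetralones, from which 11 differs in that the benzylic CH2 of the tether is the ether oxygen O1, so that the alkene is an aryl enol ether. Ring C is closed in a 6-endo-trig sense, both alkene carbons ending inside the ring. The C2 stereocentre is created in the enantio-determining hydride insertion and is controlled by the chiral bisphosphine alone, which selects one enantiotopic face of the prochiral enol ether. The step needs regioselectivity for the six-membered ketone over the 2-aryl-2-methylbenzofuran-3-one of Markovnikov insertion, which the 1,1-disubstitution should secure because a tertiary alkyl rhodium and its reductive elimination to a quaternary carbon are disfavoured; it also needs chemoselectivity over decarbonylation and over the prenyl groups, which should follow from fast intramolecular trapping of the acyl hydride, possible chelation by the flanking 6-OMOM oxygen, and the inability of the trisubstituted prenyl alkenes to reach the acyl rhodium in a small ring.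

Step 8
Reactants: 12 (2S)-5,7-bis(methoxymethoxy)-2-[4-methoxy-3-(3-methylbut-2-en-1-yl)phenyl]-8-(3-methylbut-2-en-1-yl)chroman-4-one
Product: 13 (2S)-5,7-dihydroxy-2-[4-methoxy-3-(3-methylbut-2-en-1-yl)phenyl]-8-(3-methylbut-2-en-1-yl)chroman-4-one
Conditions: 3 M HCl (aq), MeOH, 50 °C, short reaction time
Reagents that add atoms: none
Why: Acid-catalysed acetal solvolysis (MOM cleavage) in methanol; C2 should not epimerise under acid, since flavanones racemise by base-induced ring opening, and the mild temperature should spare the prenyl groups from cyclisation onto the phenols.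

Compound list
1 | 2,4,6-trihydroxybenzaldehyde | O=Cc1c(O)cc(O)cc1O | starting material
2 | 1-bromo-3-methylbut-2-ene (prenyl bromide) | CC(C)=CCBr | starting material
3 | 2,4,6-trihydroxy-3-(3-methylbut-2-en-1-yl)benzaldehyde | O=Cc1c(O)cc(O)c(CC=C(C)C)c1O | intermediate
4 | 2-hydroxy-4,6-bis(methoxymethoxy)-3-(3-methylbut-2-en-1-yl)benzaldehyde | O=Cc1c(OCOC)cc(OCOC)c(CC=C(C)C)c1O | intermediate
5 | 3-bromo-4-methoxybenzaldehyde | COc1ccc(C=O)cc1Br | starting material
6 | tributyl(3-methylbut-2-en-1-yl)stannane | CCCC[Sn](CCCC)(CCCC)CC=C(C)C | starting material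
7 | 4-methoxy-3-(3-methylbut-2-en-1-yl)benzaldehyde | COc1ccc(C=O)cc1CC=C(C)C | intermediate
8 | lithium 2-chloro-1-[4-methoxy-3-(3-methylbut-2-en-1-yl)phenyl]ethan-1-olate (racemic) | [Li+].COc1ccc(C([O-])CCl)cc1CC=C(C)C | intermediate (not isolated)
9 | rac-2-chloro-1-[4-methoxy-3-(3-methylbut-2-en-1-yl)phenyl]ethan-1-ol | COc1ccc(C(O)CCl)cc1CC=C(C)C | intermediate
10 | rac-2-{2-chloro-1-[4-methoxy-3-(3-methylbut-2-en-1-yl)phenyl]ethoxy}-4,6-bis(methoxymethoxy)-3-(3-methylbut-2-en-1-yl)benzaldehyde | COc1ccc(C(CCl)Oc2c(C=O)c(OCOC)cc(OCOC)c2CC=C(C)C)cc1CC=C(C)C | intermediate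
11 | 2-({1-[4-methoxy-3-(3-methylbut-2-en-1-yl)phenyl]ethenyl}oxy)-4,6-bis(methoxymethoxy)-3-(3-methylbut-2-en-1-yl)benzaldehyde | COc1ccc(C(=C)Oc2c(C=O)c(OCOC)cc(OCOC)c2CC=C(C)C)cc1CC=C(C)C | intermediate
12 | (2S)-5,7-bis(methoxymethoxy)-2-[4-methoxy-3-(3-methylbut-2-en-1-yl)phenyl]-8-(3-methylbut-2-en-1-yl)chroman-4-one | COc1ccc([C@@H]2CC(=O)c3c(OCOC)cc(OCOC)c(CC=C(C)C)c3O2)cc1CC=C(C)C | intermediate
13 | (2S)-5,7-dihydroxy-2-[4-methoxy-3-(3-methylbut-2-en-1-yl)phenyl]-8-(3-methylbut-2-en-1-yl)chroman-4-one | COc1ccc([C@@H]2CC(=O)c3c(O)cc(O)c(CC=C(C)C)c3O2)cc1CC=C(C)C | target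

Total step count: 8
Longest linear sequence: 6 steps (steps 3, 4, 5, 6, 7, 8 from compound 5; equally steps 1, 2, 5, 6, 7, 8 from compound 1)

Steps most likely to fail

1. Step 7 (proposed new method). The acyl rhodium hydride may lose CO before the enol ether inserts. Insertion may take the Markovnikov course and close the five-membered ring. The cationic metal may hydrolyse the enol ether, or the ligand may discriminate the two alkene faces poorly. The fallback uses known chemistry, sets out from 4 and comes back to the route at 12. Compound 4 is treated with excess MeMgBr (THF, 0 °C) to give 1-[2-hydroxy-4,6-bis(methoxymethoxy)-3-(3-methylbut-2-en-1-yl)phenyl]ethan-1-ol F1. MnO2 (CH2Cl2, rt) oxidises this benzylic alcohol to 1-[2-hydroxy-4,6-bis(methoxymethoxy)-3-(3-methylbut-2-en-1-yl)phenyl]ethan-1-one F2. Claisen–Schmidt condensation of F2 with aldehyde 7 (KOH, EtOH, rt) should give (E)-1-[2-hydroxy-4,6-bis(methoxymethoxy)-3-(3-methylbut-2-en-1-yl)phenyl]-3-[4-methoxy-3-(3-methylbut-2-en-1-yl)phenyl]prop-2-en-1-one F3. NaOAc in refluxing EtOH closes the chalcone by oxa-Michael addition of the 2'-hydroxyl to rac-5,7-bis(methoxymethoxy)-2-[4-methoxy-3-(3-methylbut-2-en-1-yl)phenyl]-8-(3-methylbut-2-en-1-yl)chroman-4-one F4. The racemate is then resolved kinetically by asymmetric transfer hydrogenation (Cp*RhCl[(R,R)-TsDPEN] or its antipode, whichever reduces the 2R ketone faster; HCO2H/Et3N, EtOAc, rt, stopped near half conversion). The 2R enantiomer is reduced to (2R,4R)-5,7-bis(methoxymethoxy)-2-[4-methoxy-3-(3-methylbut-2-en-1-yl)phenyl]-8-(3-methylbut-2-en-1-yl)chroman-4-ol F5, and the unreacted 2S ketone, separated by chromatography, is 12.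

2. Step 5. The hindered, chelated phenoxide may attack the oxyphosphonium ion too slowly, so that the activated benzylic alcohol eliminates or alkylates the hydrazide instead. The fallback sets out from 9 and comes back at 10, replacing the redox condensation by alkylation with a preformed benzylic halide. Compound 9 is converted with PPh3 and N-chlorosuccinimide (CH2Cl2, 0 °C) into 4-(1,2-dichloroethyl)-1-methoxy-2-(3-methylbut-2-en-1-yl)benzene F6. Its p-methoxybenzylic chloride should alkylate the potassium phenoxide of 4 (K2CO3, DMF, rt) at the benzylic carbon in preference to the primary one, giving 10.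

3. Step 2. Acetalisation may occur at the wrong chelated hydroxyl or go on to the tris-acetal, on top of bis-prenylation in step 1. The fallback sets out from 1 and comes back at 4, fixing the regiochemistry by construction. Compound 1 is treated with MOMCl (2 equiv) and i-Pr2NEt (CH2Cl2, 0 °C) to give 2-hydroxy-4,6-bis(methoxymethoxy)benzaldehyde F7; here the two chelated hydroxyls are equivalent. Tsuji–Trost O-allylation of F7 with tert-butyl 2-methylbut-3-en-2-yl carbonate (Pd(PPh3)4, THF, rt) should give 2-[(2-methylbut-3-en-2-yl)oxy]-4,6-bis(methoxymethoxy)benzaldehyde F8. Aromatic Claisen rearrangement of F8 (N,N-diethylaniline or toluene, 110–130 °C) transfers the allyl unit with allylic inversion to the only free ortho carbon. This places the linear prenyl group next to the liberated hydroxyl, which is compound 4.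

Further compounds
F1 | step 7 | 1-[2-hydroxy-4,6-bis(methoxymethoxy)-3-(3-methylbut-2-en-1-yl)phenyl]ethan-1-ol (racemic) | CC(O)c1c(OCOC)cc(OCOC)c(CC=C(C)C)c1O
F2 | step 7 | 1-[2-hydroxy-4,6-bis(methoxymethoxy)-3-(3-methylbut-2-en-1-yl)phenyl]ethan-1-one | CC(=O)c1c(OCOC)cc(OCOC)c(CC=C(C)C)c1O
F3 | step 7 | (E)-1-[2-hydroxy-4,6-bis(methoxymethoxy)-3-(3-methylbut-2-en-1-yl)phenyl]-3-[4-methoxy-3-(3-methylbut-2-en-1-yl)phenyl]prop-2-en-1-one | COc1ccc(/C=C/C(=O)c2c(OCOC)cc(OCOC)c(CC=C(C)C)c2O)cc1CC=C(C)C
F4 | step 7 | rac-5,7-bis(methoxymethoxy)-2-[4-methoxy-3-(3-methylbut-2-en-1-yl)phenyl]-8-(3-methylbut-2-en-1-yl)chroman-4-one | COc1ccc(C2CC(=O)c3c(OCOC)cc(OCOC)c(CC=C(C)C)c3O2)cc1CC=C(C)C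
F5 | step 7 | (2R,4R)-5,7-bis(methoxymethoxy)-2-[4-methoxy-3-(3-methylbut-2-en-1-yl)phenyl]-8-(3-methylbut-2-en-1-yl)chroman-4-ol | COc1ccc([C@H]2C[C@@H](O)c3c(OCOC)cc(OCOC)c(CC=C(C)C)c3O2)cc1CC=C(C)C
F6 | step 5 | 4-(1,2-dichloroethyl)-1-methoxy-2-(3-methylbut-2-en-1-yl)benzene (racemic) | COc1ccc(C(Cl)CCl)cc1CC=C(C)C
F7 | step 2 | 2-hydroxy-4,6-bis(methoxymethoxy)benzaldehyde | O=Cc1c(O)cc(OCOC)cc1OCOC
F8 | step 2 | 2-[(2-methylbut-3-en-2-yl)oxy]-4,6-bis(methoxymethoxy)benzaldehyde | O=Cc1c(OC(C)(C)C=C)cc(OCOC)cc1OCOC
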